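# Proposed total synthesis of jezonodione (23)

## Analysis of the target

Jezonodione (23) is a bicyclo[3.2.1]oct-3-ene-2,8-dione. In that numbering a cyclopentanone (C8 carbonyl, C1, C7, C6, C5) is bridged from C1 to C5 by the enone unit C2(=O)–C3=C4. C4 carries an (E)-3,4-dihydroxystyryl group, C6 a 3,5-dihydroxyphenyl ring and C7 a 3,4-dihydroxyphenyl ring.

There are four stereocentres, (1S,5R,6R,7R). The bridgeheads C1 and C5 are tied to each other by the bridge. The aryl groups are trans: the resorcinol ring on C6 is exo (towards C8) and the catechol ring on C7 is endo (towards the enone bridge). C1–C2 is therefore cis to the C7 aryl, and C5–C4 trans to the C6 aryl.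

The sensitive elements are:
- the 1,3-diketone whose central carbon C1 is a bridgehead and cannot enolise, so nucleophiles can open it by retro-Claisen cleavage;
- the cross-conjugated dienone;
- six free phenols, four of them in oxidisable catechols.

The main difficulty is constitutional. Seen from C8 the cyclopentanone is almost symmetric: C1 and C5 differ only in whether the neighbouring ring is 3,4- or 3,5-oxygenated. Yet C1 must become the acylated carbon and C5 the carbon bonded to the styryl-bearing C4.

The plan rests on one feature. The ring C8–C1–C7–C6–C5 with its trans aryl pair is, without C5, the [2+2] adduct of an E-stilbene and a ketene. If the ketene brings two chlorines, inserting C5 between C8 and C6 of the cyclobutanone gives a cyclopentanone in which C1 is CCl2 and C5 is CH2. The polarity of the cycloaddition places the CCl2 carbon next to the catechol-bearing C7, as the target requires.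

## Retrosynthetic reasoning

**23 from 22.** Only the six O–benzyl bonds are cut. The phenols must be masked while enolates, a Lewis acid and a palladium salt are in use. Benzyl is preferred to methyl because a boron Lewis acid removes it at −78 °C, which a dienone and a non-enolisable diketone should survive. Hydrogenolysis is excluded by the alkenes.

**22 from 20.** The C3=C4 double bond is taken out. With C3 and C4 saturated, the six-membered ring can be closed by carbonyl chemistry with no second Michael acceptor present, and the configuration at C4 in 20 becomes irrelevant. The forward dehydrogenation is regiochemically safe: the C2 ketone can enolise only towards C3, because C1 is a bridgehead, and the C8 ketone cannot enolise at all.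

**20 from 19.** The C1–C2 bond is cut. This opens the six-membered ring to a cyclopentanone whose C5 carries the chain C4–C3–C2 ending in an N-acyl oxazolidinone. The bond joins a ketone α-carbon to an acyl carbon, a Claisen retron. Forward, the C1 enolate must attack the imide carbonyl. Because the electrophile hangs from C5, only cis-1,3 bridging is possible, and this fixes C1.

**19 from 18.** Two chlorine atoms are returned to C1. While they are present only C5 has α-hydrogens, so the two α-carbons can be addressed one after the other. Forward, they are removed reductively once C5 is alkylated.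

**18 from 11 and 17.** The C4–C5 bond is cut between the nucleophilic C5 of enol silane 11 and the β-carbon of dienoyl imide 17. This brings in C2, C3, C4 and the styryl arm in one piece. Forward, the conjugate addition must occur at the β- and not the δ-carbon, and on the face of C5 away from the C6 aryl. 11 is the enol silane of 10, for which only one regioisomer can exist.

**10 from 8 and 9 (the key disconnection).** C5 is excised: C5–C8 and C5–C6 are cut and C8 is rejoined to C6, contracting the ring to cyclobutanone 8, with 9 as the source of the carbon. This is the point at which the two α-carbons become different. Forward, the aryl-bearing C6 and not the CCl2 carbon must migrate, and only one carbon may be inserted.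

**8 from 7, and 7 from 4 and 5.** 8 is one enantiomer of racemate 7. In 7 the bonds C8–C6 and C1–C7 are cut, giving stilbene 4 and the ketene 6 generated from 5. The trans aryl pair is copied from the E alkene. The orientation follows from electronics, since the para-oxygenated ring stabilises positive charge at the carbon that bonds to CCl2. Absolute configuration comes from resolution, because no asymmetric version of this cycloaddition is available for stilbenes.

**4 from 2 and 3, and 2 from 1.** The stilbene double bond is cut by a Horner–Wadsworth–Emmons disconnection, which gives the E isomer reliably. The phosphonate comes from benzylic bromide 1.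

**17 from 14 and 15, 14 from 13, and 13 from 3 and 12.** The imide N–acyl bond is cut to acid 14 and oxazolidinone 15. The dienoate comes from the same aldehyde 3 and phosphonate 12 by a vinylogous olefination.

## Alternatives that were turned down

**Alternative 1: bridging a cycloheptenone by a vinylogous Mukaiyama reaction.**
- Disconnection: C5–C8. The bicycle is traced to cycloheptenone A2, in which C8 is an exocyclic diallyl acetal carbon on C1.
- Forward key step: Me3SiOTf and Et3N turn the enone into its extended silyl dienol ether and ionise the acetal. The γ-carbon C5 attacks the oxocarbenium ion and closes the five- and six-membered rings together, giving A1.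
- For: the bicycle forms in one step with the enone already in place, so no late dehydrogenation is needed. C1 and C5 are differentiated by construction. On this point it is stronger than the chosen route.
- Against: A2 is a seven-membered ring with three contiguous stereocentres and two different aryl groups in defined positions. The regiochemical problem is only moved into its synthesis, for which no short access is apparent. A1 also carries C8 as an allyl ether, so deallylation and oxidation of a hindered bridging alcohol must follow.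
- Comparison: the endgame is more elegant, but the precursor is longer and less certain to reach. The chosen route obtains the same regiochemical information in five steps from a stilbene.

**Alternative 2: Michael–Claisen [3+3] annulation across a diarylcyclopentanone.**
- Disconnection: C4–C5 and C1–C2 together, to enol silane A4 and dienoyl imide A5.
- Forward key step: a TiCl4-mediated Mukaiyama–Michael addition, then LiN(SiMe3)2 in the same flask for the Claisen closure, giving A3.
- For: two bonds and the six-membered ring in one pot. On step economy it is clearly stronger, saving the dechlorination and a separate closure. The chosen route uses the same two bond formations, one at a time.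
- Against: everything depends on A4 being a single regioisomer. Its parent ketone has two α-methylenes that differ only in remote aryl substitution, so direct silylation would give both enol silanes. The two annulation products would be constitutional isomers with the aryl rings exchanged. A regiospecific source of A4 needs a differentiated precursor.
- Comparison: the chosen route supplies exactly that differentiation. C1 stays blocked as CCl2 until C5 has been alkylated, so regiochemistry is decided by construction and not by separation.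

**Alternative 3: Ireland–Claisen rearrangement, then rhodium hydroacylation to the cyclopentanone.**
- Disconnection: C1–C8. The cyclopentanone is traced to pent-4-enal A7, whose C5 and C6 centres come from a sigmatropic rearrangement.
- Forward key step: [Rh(nbd)2]BF4 with BINAP adds the aldehyde C–H across the 1,1-disubstituted alkene, acyl to C1 and hydrogen to C7, giving A6.
- For: the chain is on C5 before the ring exists, so regiochemistry is unambiguous. Relative and absolute configuration could come from a chair transition state and a chiral catalyst, with no resolution. Here it is stronger than the chosen route.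
- Against: A7 holds a second alkene, the styryl group, in the same 4,5-relationship to the aldehyde, so hydroacylation could go either way. The α-branched aldehyde invites decarbonylation and epimerisation. C7 must form trans to C6 in a crowded substrate. The sequence to A7 is long, and ring closure onto the N-methoxy-N-methylamide and dehydrogenation still remain.
- Comparison: the chosen route makes the ring and the trans aryl pair in one cycloaddition from simple materials. It pays for this with a resolution.

Key step: step 5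

## Route

Remark on the chemistry: 9 is used as a freshly prepared ethereal solution (from N-methyl-N-nitroso-p-toluenesulfonamide and KOH). The chromatographic resolution is counted as a step. Benzyl ethers protect all six phenols throughout.

Step 1
Reactants: 1 3,5-bis(benzyloxy)benzyl bromide
Product: 2 diethyl {[3,5-bis(benzyloxy)phenyl]methyl}phosphonate
Conditions: P(OEt)3 (neat), 140 °C
Reagents that add atoms: triethyl phosphite, CCOP(OCC)OCC
Why: Michaelis–Arbuzov reaction; phosphorus displaces the benzylic bromide and bromide then dealkylates the phosphonium ion.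

Step 2
Reactants: 2 diethyl {[3,5-bis(benzyloxy)phenyl]methyl}phosphonate; 3 3,4-bis(benzyloxy)benzaldehyde
Product: 4 (E)-3,3′,4,5′-tetrakis(benzyloxy)stilbene
Conditions: KOtBu, THF, 0 °C → rt
Reagents that add atoms: none
Why: Horner–Wadsworth–Emmons olefination; a stabilised benzylic phosphonate anion and an aryl aldehyde should give the E-stilbene, whose geometry later becomes the trans C6/C7 relationship.

Step 3
Reactants: 4 (E)-3,3′,4,5′-tetrakis(benzyloxy)stilbene; 5 trichloroacetyl chloride
Product: 7 (3RS,4RS)-3-[3,4-bis(benzyloxy)phenyl]-4-[3,5-bis(benzyloxy)phenyl]-2,2-dichlorocyclobutan-1-one (racemic, aryl groups trans), via dichloroketene 6 (not isolated)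
Conditions: Zn–Cu couple, Et2O/DME, slow addition of 5, rt → 35 °C
Reagents that add atoms: trichloroacetyl chloride (5), O=C(Cl)C(Cl)(Cl)Cl
Why: Ketene–alkene [2+2] cycloaddition of 6, made in the flask by zinc dechlorination of 5, with DME binding the ZnCl2 formed. The ketene carbonyl carbon bonds to the alkene carbon bearing the 3,5-dioxygenated ring, because the positive charge building up on the other carbon is stabilised by the para-benzyloxy group; the CCl2 carbon therefore ends next to the catechol-bearing carbon. Both stereocentres are set relative to each other by suprafacial addition to the E alkene.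

Step 4
Reactants: 7 (3RS,4RS)-3-[3,4-bis(benzyloxy)phenyl]-4-[3,5-bis(benzyloxy)phenyl]-2,2-dichlorocyclobutan-1-one
Product: 8 (3S,4S)-3-[3,4-bis(benzyloxy)phenyl]-4-[3,5-bis(benzyloxy)phenyl]-2,2-dichlorocyclobutan-1-one
Conditions: preparative SFC on amylose tris(3,5-dimethylphenylcarbamate), CO2/iPrOH, 35 °C
Reagents that add atoms: none
Why: Physical separation of enantiomers on a chiral stationary phase, with no bond made or broken; the (3S,4S) fraction is to be identified by anomalous-dispersion X-ray analysis, for which the two chlorine atoms serve. This step fixes the absolute configuration of C6 and C7.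

Step 5
Reactants: 8 (3S,4S)-3-[3,4-bis(benzyloxy)phenyl]-4-[3,5-bis(benzyloxy)phenyl]-2,2-dichlorocyclobutan-1-one; 9 diazomethane
Product: 10 (3S,4S)-3-[3,4-bis(benzyloxy)phenyl]-4-[3,5-bis(benzyloxy)phenyl]-2,2-dichlorocyclopentan-1-one (aryl groups trans)
Conditions: CH2N2 (ethereal, small excess, in portions), MeOH (cat.), Et2O, 0 °C; AcOH quench
Reagents that add atoms: diazomethane (9), C=[N+]=[N-]
Why: Diazomethane adds through carbon to the ketone of 8, which ring strain and the two α-chlorines make strongly electrophilic, giving a diazonium betaine. Loss of N2 is coupled to a 1,2-shift of a ring bond onto the exocyclic methylene; the closest known reaction type is the diazomethane ring enlargement of α,α-dichlorocyclobutanones, a Tiffeneau–Demjanov-type homologation. The five-membered ring therefore arises by ring enlargement and not by end-to-end cyclisation: the addition forms C5–C8 and the shift of C6 from C8 to C5 forms C5–C6. No stereocentre is created; C6 migrates with retention and C7 is untouched, so the trans aryl pair and the configuration of 8 pass into 10. The first selectivity needed is migration of C6 and not C1: the CCl2 carbon is too electron-poor to carry the charge of a migrating terminus, whereas C6 is a secondary benzylic carbon, so C5 is placed on the resorcinol side. The second is a single insertion: 10 is an unstrained, far less electrophilic ketone, and the reagent is added in portions at 0 °C until 8 is consumed. Fast strain-releasing migration should also keep epoxide formation, the usual side path, small. After this step C6 is no longer α to the carbonyl, so the benzylic centre can no longer epimerise.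

Step 6
Reactants: 10 (3S,4S)-3-[3,4-bis(benzyloxy)phenyl]-4-[3,5-bis(benzyloxy)phenyl]-2,2-dichlorocyclopentan-1-one
Product: 11 {[(3S,4S)-4-[3,4-bis(benzyloxy)phenyl]-3-[3,5-bis(benzyloxy)phenyl]-5,5-dichlorocyclopent-1-en-1-yl]oxy}trimethylsilane
Conditions: Me3SiCl, then LiN(SiMe3)2, THF, −78 °C; pentane, filtration (used crude)
Reagents that add atoms: chlorotrimethylsilane, C[Si](C)(C)Cl
Why: Kinetic enolisation with O-silylation; only C5 carries α-hydrogens, so the chlorines on C1 make the enol silane regiodefined. Me3SiCl present from the start traps the enolate before it can displace chloride or eliminate HCl.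

Step 7
Reactants: 3 3,4-bis(benzyloxy)benzaldehyde; 12 ethyl (2E)-4-(diethoxyphosphoryl)but-2-enoate (triethyl 4-phosphonocrotonate)
Product: 13 ethyl (2E,4E)-5-[3,4-bis(benzyloxy)phenyl]penta-2,4-dienoate
Conditions: LiN(SiMe3)2, THF, −78 → 0 °C
Reagents that add atoms: none
Why: Vinylogous Horner–Wadsworth–Emmons olefination; the phosphonate anion reacts through its γ-carbon and should give the (2E,4E)-dienoate.

Step 8
Reactants: 13 ethyl (2E,4E)-5-[3,4-bis(benzyloxy)phenyl]penta-2,4-dienoate
Product: 14 (2E,4E)-5-[3,4-bis(benzyloxy)phenyl]penta-2,4-dienoic acid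
Conditions: LiOH, THF/MeOH/H2O, 45 °C; then aq. HCl
Reagents that add atoms: lithium hydroxide (LiOH), [Li+].[OH-]
Why: Ester saponification; the diene and the benzyl ethers are stable to aqueous hydroxide.

Step 9
Reactants: 14 (2E,4E)-5-[3,4-bis(benzyloxy)phenyl]penta-2,4-dienoic acid; 15 1,3-oxazolidin-2-one
Product: 17 3-{(2E,4E)-5-[3,4-bis(benzyloxy)phenyl]penta-2,4-dienoyl}-1,3-oxazolidin-2-one, via mixed pivalic anhydride 16 (not isolated)
Conditions: PivCl, Et3N, THF, −20 °C; then 15, LiCl, −20 °C → rt
Reagents that add atoms: none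
Why: N-Acylation of an oxazolidinone through a mixed anhydride; LiCl activates the N–H towards the amine base, and attack occurs at the less hindered, non-pivaloyl carbonyl.

Step 10
Reactants: 11 {[(3S,4S)-4-[3,4-bis(benzyloxy)phenyl]-3-[3,5-bis(benzyloxy)phenyl]-5,5-dichlorocyclopent-1-en-1-yl]oxy}trimethylsilane; 17 3-{(2E,4E)-5-[3,4-bis(benzyloxy)phenyl]penta-2,4-dienoyl}-1,3-oxazolidin-2-one
Product: 18 3-{(4E)-5-[3,4-bis(benzyloxy)phenyl]-3-[(1S,2S,3S)-3-[3,4-bis(benzyloxy)phenyl]-2-[3,5-bis(benzyloxy)phenyl]-4,4-dichloro-5-oxocyclopentyl]pent-4-enoyl}-1,3-oxazolidin-2-one (ring substituents all-trans; both epimers at C3 of the pentenoyl chain)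
Conditions: 17, TiCl4, CH2Cl2, −78 °C; then 11, −78 → −40 °C; aq. NaHCO3
Reagents that add atoms: none
Why: Mukaiyama–Michael addition; TiCl4 chelates both imide carbonyls of 17 and the enol silane attacks the β-carbon (future C4), the δ-carbon being deactivated and shielded by its donor aryl group. C5 is set by approach anti to the adjacent C6 aryl, and being α to the ketone it can also settle into this trans arrangement. The chain stereocentre (C4) forms as a mixture that does not matter, since C4 becomes sp2 in step 13.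

Step 11
Reactants: 18 3-{(4E)-5-[3,4-bis(benzyloxy)phenyl]-3-[(1S,2S,3S)-3-[3,4-bis(benzyloxy)phenyl]-2-[3,5-bis(benzyloxy)phenyl]-4,4-dichloro-5-oxocyclopentyl]pent-4-enoyl}-1,3-oxazolidin-2-one
Product: 19 3-{(4E)-5-[3,4-bis(benzyloxy)phenyl]-3-[(1S,2R,3S)-3-[3,4-bis(benzyloxy)phenyl]-2-[3,5-bis(benzyloxy)phenyl]-5-oxocyclopentyl]pent-4-enoyl}-1,3-oxazolidin-2-one (both epimers at C3 of the chain)
Conditions: Zn dust, AcOH/THF, rt → 45 °C
Reagents that add atoms: none
Why: Zinc reduction of an α,α-dichloro ketone: two successive C–Cl reductions through zinc enolates that AcOH protonates at C1. Imide, alkenes and benzyl ethers are inert, and the ring stereocentres are untouched (the change of descriptor at the resorcinol-bearing carbon is only a change of CIP priorities).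

Step 12
Reactants: 19 3-{(4E)-5-[3,4-bis(benzyloxy)phenyl]-3-[(1S,2R,3S)-3-[3,4-bis(benzyloxy)phenyl]-2-[3,5-bis(benzyloxy)phenyl]-5-oxocyclopentyl]pent-4-enoyl}-1,3-oxazolidin-2-one
Product: 20 (1S,5S,6R,7R)-7-[3,4-bis(benzyloxy)phenyl]-6-[3,5-bis(benzyloxy)phenyl]-4-{(E)-2-[3,4-bis(benzyloxy)phenyl]ethenyl}bicyclo[3.2.1]octane-2,8-dione (6-aryl exo, 7-aryl endo; both C4 epimers)
Conditions: LiN(SiMe3)2 (2.2 equiv), THF, −78 → −20 °C; AcOH, −78 °C
Reagents that add atoms: none
Why: Intramolecular Claisen (Dieckmann-type) acylation of the C1 ketone enolate by the imide carbonyl, a 6-(enolendo)-exo-trig closure; the C5 enolate could only form a four-membered ring, so only C1 closes. C1 is set by the tether: the chain on C5 can deliver C2 only to its own face, which is the face cis to the C7 aryl. The oxazolidinide leaving group is a poor nucleophile for reopening the diketone, and the second equivalent of base holds the product as its C2/C3 enolate until the acidic quench.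

Step 13
Reactants: 20 (1S,5S,6R,7R)-7-[3,4-bis(benzyloxy)phenyl]-6-[3,5-bis(benzyloxy)phenyl]-4-{(E)-2-[3,4-bis(benzyloxy)phenyl]ethenyl}bicyclo[3.2.1]octane-2,8-dione
Product: 22 (1S,5R,6R,7R)-7-[3,4-bis(benzyloxy)phenyl]-6-[3,5-bis(benzyloxy)phenyl]-4-{(E)-2-[3,4-bis(benzyloxy)phenyl]ethenyl}bicyclo[3.2.1]oct-3-ene-2,8-dione, via trimethylsilyl enol ether 21 (not isolated)
Conditions: Me3SiOTf, Et3N, CH2Cl2, 0 °C; then Pd(OAc)2, MeCN, rt
Reagents that add atoms: none
Why: Saegusa–Ito dehydrogenation; C1 is a bridgehead, so the C2 ketone can be silylated only towards C3. Divalent palladium from Pd(OAc)2 forms the oxa-π-allyl complex, and β-hydride elimination of the C4 hydrogen gives C3=C4. Both C4 epimers of 20 converge on one enone.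

Step 14
Reactants: 22 (1S,5R,6R,7R)-7-[3,4-bis(benzyloxy)phenyl]-6-[3,5-bis(benzyloxy)phenyl]-4-{(E)-2-[3,4-bis(benzyloxy)phenyl]ethenyl}bicyclo[3.2.1]oct-3-ene-2,8-dione
Product: 23 jezonodione, (1S,5R,6R,7R)-7-(3,4-dihydroxyphenyl)-6-(3,5-dihydroxyphenyl)-4-[(E)-2-(3,4-dihydroxyphenyl)ethenyl]bicyclo[3.2.1]oct-3-ene-2,8-dione
Conditions: BCl3, C6HMe5, CH2Cl2, −78 °C; MeOH quench
Reagents that add atoms: none
Why: Lewis acid cleavage of aryl benzyl ethers with pentamethylbenzene as a non-basic benzyl cation scavenger. At −78 °C the dienone, the styryl double bond and the 1,3-diketone should be left alone, and the scavenger keeps benzyl cations off the electron-rich rings. No stereocentre is touched.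

## Compound list

1 | 3,5-bis(benzyloxy)benzyl bromide | BrCc1cc(OCc2ccccc2)cc(OCc2ccccc2)c1 | starting material
2 | diethyl {[3,5-bis(benzyloxy)phenyl]methyl}phosphonate | CCOP(=O)(Cc1cc(OCc2ccccc2)cc(OCc2ccccc2)c1)OCC | intermediate
3 | 3,4-bis(benzyloxy)benzaldehyde | O=Cc1ccc(OCc2ccccc2)c(OCc2ccccc2)c1 | starting material
4 | (E)-3,3′,4,5′-tetrakis(benzyloxy)stilbene | c1(/C=C/c2cc(OCc3ccccc3)cc(OCc3ccccc3)c2)ccc(OCc2ccccc2)c(OCc2ccccc2)c1 | intermediate
5 | trichloroacetyl chloride | O=C(Cl)C(Cl)(Cl)Cl | starting material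
6 | dichloroketene | O=C=C(Cl)Cl | intermediate
7 | (3RS,4RS)-3-[3,4-bis(benzyloxy)phenyl]-4-[3,5-bis(benzyloxy)phenyl]-2,2-dichlorocyclobutan-1-one (racemate, both enantiomers written) | O=C1C(Cl)(Cl)[C@H](c2ccc(OCc3ccccc3)c(OCc3ccccc3)c2)[C@H]1c1cc(OCc2ccccc2)cc(OCc2ccccc2)c1.O=C1C(Cl)(Cl)[C@@H](c2ccc(OCc3ccccc3)c(OCc3ccccc3)c2)[C@@H]1c1cc(OCc2ccccc2)cc(OCc2ccccc2)c1 | intermediate
8 | (3S,4S)-3-[3,4-bis(benzyloxy)phenyl]-4-[3,5-bis(benzyloxy)phenyl]-2,2-dichlorocyclobutan-1-one | O=C1C(Cl)(Cl)[C@H](c2ccc(OCc3ccccc3)c(OCc3ccccc3)c2)[C@H]1c1cc(OCc2ccccc2)cc(OCc2ccccc2)c1 | intermediate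
9 | diazomethane | C=[N+]=[N-] | starting material
10 | (3S,4S)-3-[3,4-bis(benzyloxy)phenyl]-4-[3,5-bis(benzyloxy)phenyl]-2,2-dichlorocyclopentan-1-one | O=C1C[C@H](c2cc(OCc3ccccc3)cc(OCc3ccccc3)c2)[C@@H](c2ccc(OCc3ccccc3)c(OCc3ccccc3)c2)C1(Cl)Cl | intermediate
11 | {[(3S,4S)-4-[3,4-bis(benzyloxy)phenyl]-3-[3,5-bis(benzyloxy)phenyl]-5,5-dichlorocyclopent-1-en-1-yl]oxy}trimethylsilane | C[Si](C)(C)OC1=C[C@H](c2cc(OCc3ccccc3)cc(OCc3ccccc3)c2)[C@@H](c2ccc(OCc3ccccc3)c(OCc3ccccc3)c2)C1(Cl)Cl | intermediate
12 | ethyl (2E)-4-(diethoxyphosphoryl)but-2-enoate | CCOC(=O)/C=C/CP(=O)(OCC)OCC | starting material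
13 | ethyl (2E,4E)-5-[3,4-bis(benzyloxy)phenyl]penta-2,4-dienoate | CCOC(=O)/C=C/C=C/c1ccc(OCc2ccccc2)c(OCc2ccccc2)c1 | intermediate
14 | (2E,4E)-5-[3,4-bis(benzyloxy)phenyl]penta-2,4-dienoic acid | OC(=O)/C=C/C=C/c1ccc(OCc2ccccc2)c(OCc2ccccc2)c1 | intermediate
15 | 1,3-oxazolidin-2-one | O=C1NCCO1 | starting material
16 | (2E,4E)-5-[3,4-bis(benzyloxy)phenyl]penta-2,4-dienoic 2,2-dimethylpropanoic anhydride | CC(C)(C)C(=O)OC(=O)/C=C/C=C/c1ccc(OCc2ccccc2)c(OCc2ccccc2)c1 | intermediate
17 | 3-{(2E,4E)-5-[3,4-bis(benzyloxy)phenyl]penta-2,4-dienoyl}-1,3-oxazolidin-2-one | O=C(/C=C/C=C/c1ccc(OCc2ccccc2)c(OCc2ccccc2)c1)N1CCOC1=O | intermediate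
18 | 3-{(4E)-5-[3,4-bis(benzyloxy)phenyl]-3-[(1S,2S,3S)-3-[3,4-bis(benzyloxy)phenyl]-2-[3,5-bis(benzyloxy)phenyl]-4,4-dichloro-5-oxocyclopentyl]pent-4-enoyl}-1,3-oxazolidin-2-one (chain C3 unspecified) | O=C1[C@@H](C(/C=C/c2ccc(OCc3ccccc3)c(OCc3ccccc3)c2)CC(=O)N2CCOC2=O)[C@H](c2cc(OCc3ccccc3)cc(OCc3ccccc3)c2)[C@@H](c2ccc(OCc3ccccc3)c(OCc3ccccc3)c2)C1(Cl)Cl | intermediate
19 | 3-{(4E)-5-[3,4-bis(benzyloxy)phenyl]-3-[(1S,2R,3S)-3-[3,4-bis(benzyloxy)phenyl]-2-[3,5-bis(benzyloxy)phenyl]-5-oxocyclopentyl]pent-4-enoyl}-1,3-oxazolidin-2-one (chain C3 unspecified) | O=C1[C@@H](C(/C=C/c2ccc(OCc3ccccc3)c(OCc3ccccc3)c2)CC(=O)N2CCOC2=O)[C@H](c2cc(OCc3ccccc3)cc(OCc3ccccc3)c2)[C@@H](c2ccc(OCc3ccccc3)c(OCc3ccccc3)c2)C1 | intermediate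
20 | (1S,5S,6R,7R)-7-[3,4-bis(benzyloxy)phenyl]-6-[3,5-bis(benzyloxy)phenyl]-4-{(E)-2-[3,4-bis(benzyloxy)phenyl]ethenyl}bicyclo[3.2.1]octane-2,8-dione (C4 unspecified) | O=C1CC(/C=C/c2ccc(OCc3ccccc3)c(OCc3ccccc3)c2)[C@@H]2C(=O)[C@H]1[C@H](c1ccc(OCc3ccccc3)c(OCc3ccccc3)c1)[C@H]2c1cc(OCc2ccccc2)cc(OCc2ccccc2)c1 | intermediate
21 | trimethylsilyl enol ether of 20 with a C2=C3 double bond (2-trimethylsilyloxy-8-oxobicyclo[3.2.1]oct-2-ene; configuration at C1, C5, C6, C7 as in 20) | C[Si](C)(C)OC1=CC(/C=C/c2ccc(OCc3ccccc3)c(OCc3ccccc3)c2)[C@@H]2C(=O)[C@H]1[C@H](c1ccc(OCc3ccccc3)c(OCc3ccccc3)c1)[C@H]2c1cc(OCc2ccccc2)cc(OCc2ccccc2)c1 | intermediate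
22 | (1S,5R,6R,7R)-7-[3,4-bis(benzyloxy)phenyl]-6-[3,5-bis(benzyloxy)phenyl]-4-{(E)-2-[3,4-bis(benzyloxy)phenyl]ethenyl}bicyclo[3.2.1]oct-3-ene-2,8-dione | O=C1C=C(/C=C/c2ccc(OCc3ccccc3)c(OCc3ccccc3)c2)[C@@H]2C(=O)[C@H]1[C@H](c1ccc(OCc3ccccc3)c(OCc3ccccc3)c1)[C@H]2c1cc(OCc2ccccc2)cc(OCc2ccccc2)c1 | intermediate
23 | jezonodione, (1S,5R,6R,7R)-7-(3,4-dihydroxyphenyl)-6-(3,5-dihydroxyphenyl)-4-[(E)-2-(3,4-dihydroxyphenyl)ethenyl]bicyclo[3.2.1]oct-3-ene-2,8-dione | O=C1C=C(/C=C/c2ccc(O)c(O)c2)[C@@H]2C(=O)[C@H]1[C@H](c1ccc(O)c(O)c1)[C@H]2c1cc(O)cc(O)c1 | target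

## Step count and least certain steps

Total: 14 steps (13 reactions and one chromatographic resolution). Longest linear sequence: 11 steps (steps 1–6 and 10–14, from 1). Steps 7–9 form a three-step branch to 17.

**Step 5 (key step).** What may go wrong: migration of the wrong ring bond, a second insertion into the product, or epoxide formation in place of the shift. Fallback: starting from 8, a Lewis-acid-catalysed homologation with Me3SiCHN2 (Sc(OTf)3 cat., toluene, 0 °C). The bulkier reagent should insert once and give the C-silylated ketone (3S,4S)-3-[3,4-bis(benzyloxy)phenyl]-4-[3,5-bis(benzyloxy)phenyl]-2,2-dichloro-5-(trimethylsilyl)cyclopentan-1-one F1. Protodesilylation (KF, MeOH) returns to the route at 10.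

**Step 10.** What may go wrong: sluggish addition because the CCl2 group lowers the nucleophilicity of the enol silane, chloride abstraction from the allylic CCl2 carbon by the Lewis acid, or competing 1,6-addition to the dienoyl imide. Fallback: the roles of the partners are reversed, setting out from 11 and 3.
- 3 is homologated (Ph3P=CHCHO, toluene, 80 °C) to (2E)-3-[3,4-bis(benzyloxy)phenyl]prop-2-enal F2.
- Mukaiyama aldol addition of 11 to F2 (BF3·OEt2, CH2Cl2, −78 °C) gives the 5-(1-hydroxy-3-arylprop-2-enyl) derivative of 10, F3.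
- Acid-catalysed dehydration (TsOH cat., toluene) gives the cross-conjugated (5E)-5-(3-arylprop-2-enylidene) derivative of 10, F4.
- TiCl4-mediated Mukaiyama–Michael addition of the silyl ketene N,O-acetal 3-{1-[(tert-butyldimethylsilyl)oxy]ethenyl}-1,3-oxazolidin-2-one F5 (from 3-acetyl-1,3-oxazolidin-2-one, tBuMe2SiOTf, Et3N) to F4, followed by protonation at C5, returns to the route at 18.

**Step 12.** What may go wrong: competitive deprotonation of the imide α-methylene with loss of the oxazolidinone, O-acylation of the enolate in place of C-acylation, retro-Michael fragmentation on warming, or retro-Claisen opening during work-up. Fallback: the bond is made by an aldol reaction and the oxidation level corrected afterwards, setting out from 19.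
- LiBH4 (THF/MeOH) reduces imide and ketone to the diol (4E)-5-[3,4-bis(benzyloxy)phenyl]-3-[3-[3,4-bis(benzyloxy)phenyl]-2-[3,5-bis(benzyloxy)phenyl]-5-hydroxycyclopentyl]pent-4-en-1-ol F6.
- Dess–Martin periodinane gives the keto aldehyde (4E)-5-[3,4-bis(benzyloxy)phenyl]-3-[(1S,2R,3S)-3-[3,4-bis(benzyloxy)phenyl]-2-[3,5-bis(benzyloxy)phenyl]-5-oxocyclopentyl]pent-4-enal F7.
- Acid-catalysed bridged aldol addition of C1 to the aldehyde (aq. HCl, THF) gives the 2-hydroxy analogue of 20, F8.
- A second Dess–Martin oxidation returns to the route at 20.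

**Step 3.** What may go wrong: slow cycloaddition to the trans-disubstituted alkene, so that ketene oligomerisation dominates, or Lewis-acid-induced ring opening of the donor-substituted cyclobutanone. Fallback: setting out from 4, irradiation (365 nm, MeCN) gives the more reactive (Z)-3,3′,4,5′-tetrakis(benzyloxy)stilbene F9. The same cycloaddition then gives the cis adduct (3RS,4SR)-3-[3,4-bis(benzyloxy)phenyl]-4-[3,5-bis(benzyloxy)phenyl]-2,2-dichlorocyclobutan-1-one F10. Acid-mediated epimerisation at the benzylic α-carbon through the enol (CF3CO2H cat., CH2Cl2) to the more stable trans isomer returns to the route at 7. The epimerisation is itself unproven on this system, and it must be run under acid, since amine bases are likely to trigger chlorine migration.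

**Step 14.** What may go wrong: incomplete sixfold cleavage, addition of chloride or benzyl cations to the dienone, opening of the diketone on quench, or air oxidation of the catechols. Fallback: the benzyl groups are removed before the enone exists, setting out from 20.
- BCl3, C6HMe5 (CH2Cl2, −78 °C) gives 3,4-dihydrojezonodione F11.
- tBuMe2SiCl, imidazole (DMF) gives its hexakis-O-(tert-butyldimethylsilyl) ether F12.
- Saegusa–Ito dehydrogenation (Me3SiOTf, Et3N; Pd(OAc)2, MeCN), through the C2 trimethylsilyl enol ether of F12, F13, gives hexakis-O-(tert-butyldimethylsilyl)jezonodione F14.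
- HF·pyridine (THF, 0 °C) returns to the route at 23.

## Further compounds

F1 | step 5 | (3S,4S)-3-[3,4-bis(benzyloxy)phenyl]-4-[3,5-bis(benzyloxy)phenyl]-2,2-dichloro-5-(trimethylsilyl)cyclopentan-1-one (C5 unspecified) | O=C1C([Si](C)(C)C)[C@H](c2cc(OCc3ccccc3)cc(OCc3ccccc3)c2)[C@@H](c2ccc(OCc3ccccc3)c(OCc3ccccc3)c2)C1(Cl)Cl
F2 | step 10 | (2E)-3-[3,4-bis(benzyloxy)phenyl]prop-2-enal | O=C/C=C/c1ccc(OCc2ccccc2)c(OCc2ccccc2)c1
F3 | step 10 | 5-{(2E)-1-hydroxy-3-[3,4-bis(benzyloxy)phenyl]prop-2-enyl} derivative of 10 (carbinol centre unspecified) | O=C1[C@@H](C(O)/C=C/c2ccc(OCc3ccccc3)c(OCc3ccccc3)c2)[C@H](c2cc(OCc3ccccc3)cc(OCc3ccccc3)c2)[C@@H](c2ccc(OCc3ccccc3)c(OCc3ccccc3)c2)C1(Cl)Cl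
F4 | step 10 | (5E)-5-{(2E)-3-[3,4-bis(benzyloxy)phenyl]prop-2-enylidene} derivative of 10 | O=C1/C(=C/C=C/c2ccc(OCc3ccccc3)c(OCc3ccccc3)c2)[C@H](c2cc(OCc3ccccc3)cc(OCc3ccccc3)c2)[C@@H](c2ccc(OCc3ccccc3)c(OCc3ccccc3)c2)C1(Cl)Cl
F5 | step 10 | 3-{1-[(tert-butyldimethylsilyl)oxy]ethenyl}-1,3-oxazolidin-2-one | C=C(O[Si](C)(C)C(C)(C)C)N1CCOC1=O
F6 | step 12 | (4E)-5-[3,4-bis(benzyloxy)phenyl]-3-[3-[3,4-bis(benzyloxy)phenyl]-2-[3,5-bis(benzyloxy)phenyl]-5-hydroxycyclopentyl]pent-4-en-1-ol (carbinol and chain C3 centres unspecified) | OC1[C@@H](C(/C=C/c2ccc(OCc3ccccc3)c(OCc3ccccc3)c2)CCO)[C@H](c2cc(OCc3ccccc3)cc(OCc3ccccc3)c2)[C@@H](c2ccc(OCc3ccccc3)c(OCc3ccccc3)c2)C1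
F7 | step 12 | (4E)-5-[3,4-bis(benzyloxy)phenyl]-3-[(1S,2R,3S)-3-[3,4-bis(benzyloxy)phenyl]-2-[3,5-bis(benzyloxy)phenyl]-5-oxocyclopentyl]pent-4-enal (chain C3 unspecified) | O=C1[C@@H](C(/C=C/c2ccc(OCc3ccccc3)c(OCc3ccccc3)c2)CC=O)[C@H](c2cc(OCc3ccccc3)cc(OCc3ccccc3)c2)[C@@H](c2ccc(OCc3ccccc3)c(OCc3ccccc3)c2)C1
F8 | step 12 | 2-hydroxy analogue of 20: 7-[3,4-bis(benzyloxy)phenyl]-6-[3,5-bis(benzyloxy)phenyl]-4-{(E)-2-[3,4-bis(benzyloxy)phenyl]ethenyl}-2-hydroxybicyclo[3.2.1]octan-8-one (C2 and C4 unspecified) | OC1CC(/C=C/c2ccc(OCc3ccccc3)c(OCc3ccccc3)c2)[C@@H]2C(=O)[C@H]1[C@H](c1ccc(OCc3ccccc3)c(OCc3ccccc3)c1)[C@H]2c1cc(OCc2ccccc2)cc(OCc2ccccc2)c1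
F9 | step 3 | (Z)-3,3′,4,5′-tetrakis(benzyloxy)stilbene | c1(/C=C\c2cc(OCc3ccccc3)cc(OCc3ccccc3)c2)ccc(OCc2ccccc2)c(OCc2ccccc2)c1
F10 | step 3 | (3RS,4SR)-3-[3,4-bis(benzyloxy)phenyl]-4-[3,5-bis(benzyloxy)phenyl]-2,2-dichlorocyclobutan-1-one (racemate, aryl groups cis, both enantiomers written) | O=C1C(Cl)(Cl)[C@H](c2ccc(OCc3ccccc3)c(OCc3ccccc3)c2)[C@@H]1c1cc(OCc2ccccc2)cc(OCc2ccccc2)c1.O=C1C(Cl)(Cl)[C@@H](c2ccc(OCc3ccccc3)c(OCc3ccccc3)c2)[C@H]1c1cc(OCc2ccccc2)cc(OCc2ccccc2)c1
F11 | step 14 | 3,4-dihydrojezonodione (C4 unspecified) | O=C1CC(/C=C/c2ccc(O)c(O)c2)[C@@H]2C(=O)[C@H]1[C@H](c1ccc(O)c(O)c1)[C@H]2c1cc(O)cc(O)c1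
F12 | step 14 | hexakis-O-(tert-butyldimethylsilyl) ether of F11 | O=C1CC(/C=C/c2ccc(O[Si](C)(C)C(C)(C)C)c(O[Si](C)(C)C(C)(C)C)c2)[C@@H]2C(=O)[C@H]1[C@H](c1ccc(O[Si](C)(C)C(C)(C)C)c(O[Si](C)(C)C(C)(C)C)c1)[C@H]2c1cc(O[Si](C)(C)C(C)(C)C)cc(O[Si](C)(C)C(C)(C)C)c1
F13 | step 14 | C2 trimethylsilyl enol ether of F12 (C2=C3) | C[Si](C)(C)OC1=CC(/C=C/c2ccc(O[Si](C)(C)C(C)(C)C)c(O[Si](C)(C)C(C)(C)C)c2)[C@@H]2C(=O)[C@H]1[C@H](c1ccc(O[Si](C)(C)C(C)(C)C)c(O[Si](C)(C)C(C)(C)C)c1)[C@H]2c1cc(O[Si](C)(C)C(C)(C)C)cc(O[Si](C)(C)C(C)(C)C)c1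
F14 | step 14 | hexakis-O-(tert-butyldimethylsilyl)jezonodione | O=C1C=C(/C=C/c2ccc(O[Si](C)(C)C(C)(C)C)c(O[Si](C)(C)C(C)(C)C)c2)[C@@H]2C(=O)[C@H]1[C@H](c1ccc(O[Si](C)(C)C(C)(C)C)c(O[Si](C)(C)C(C)(C)C)c1)[C@H]2c1cc(O[Si](C)(C)C(C)(C)C)cc(O[Si](C)(C)C(C)(C)C)c1
A1 | alternative 1 | 8-deoxo-8-(prop-2-enyloxy) hexa-O-methyl ether of 23 (C8 epimer arbitrary) | O=C1C=C(/C=C/c2ccc(OC)c(OC)c2)[C@@H]2[C@H](OCC=C)[C@H]1[C@H](c1ccc(OC)c(OC)c1)[C@H]2c1cc(OC)cc(OC)c1
A2 | alternative 1 | 7-[bis(prop-2-enyloxy)methyl]-6-(3,4-dimethoxyphenyl)-5-(3,5-dimethoxyphenyl)-3-[(E)-2-(3,4-dimethoxyphenyl)ethenyl]cyclohept-2-en-1-one (aryl groups trans) | O=C1C=C(/C=C/c2ccc(OC)c(OC)c2)C[C@H](c2cc(OC)cc(OC)c2)[C@@H](c2ccc(OC)c(OC)c2)[C@@H]1C(OCC=C)OCC=C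
A3 | alternative 2 | 3,4-dihydro hexa-O-methyl ether of 23 (C4 epimer arbitrary) | O=C1C[C@H](/C=C/c2ccc(OC)c(OC)c2)[C@@H]2C(=O)[C@H]1[C@H](c1ccc(OC)c(OC)c1)[C@H]2c1cc(OC)cc(OC)c1
A4 | alternative 2 | {[4-(3,4-dimethoxyphenyl)-3-(3,5-dimethoxyphenyl)cyclopent-1-en-1-yl]oxy}trimethylsilane (aryl groups trans) | C[Si](C)(C)OC1=C[C@H](c2cc(OC)cc(OC)c2)[C@@H](c2ccc(OC)c(OC)c2)C1
A5 | alternative 2 | 3-[(2E,4E)-5-(3,4-dimethoxyphenyl)penta-2,4-dienoyl]-1,3-oxazolidin-2-one | O=C(/C=C/C=C/c1ccc(OC)c(OC)c1)N1CCOC1=O
A6 | alternative 3 | trans-4-(3,4-dimethoxyphenyl)-3-(3,5-dimethoxyphenyl)cyclopentan-1-one carrying at C2 the (E)-1-(3,4-dimethoxyphenyl)-5-[methoxy(methyl)amino]-5-oxopent-1-en-3-yl chain (chain epimer arbitrary) | O=C1C[C@H](c2ccc(OC)c(OC)c2)[C@@H](c2cc(OC)cc(OC)c2)[C@@H]1[C@@H](/C=C/c1ccc(OC)c(OC)c1)CC(=O)N(C)OC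
A7 | alternative 3 | 4-(3,4-dimethoxyphenyl)-3-(3,5-dimethoxyphenyl)-2-{(E)-1-(3,4-dimethoxyphenyl)-5-[methoxy(methyl)amino]-5-oxopent-1-en-3-yl}pent-4-enal | O=C[C@@H]([C@@H](/C=C/c1ccc(OC)c(OC)c1)CC(=O)N(C)OC)[C@H](c1cc(OC)cc(OC)c1)C(=C)c1ccc(OC)c(OC)c1
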